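Ring C of the flavanone half is cut at O1–C2 and at C4–C4a. This leaves 3,5-dimethoxyphenol and a three-carbon 1,3-dielectrophile that already carries the kaempferol 3-O-aryl ether. In one flask operation the phenol oxygen inverts an (R)-benzylic carbinol (Mitsunobu) to set C2 as S. TFA/TFAA then unmask the tert-butyl ester and drive acylation of ring A. The precursor is an open-chain (R)-β-hydroxy tert-butyl ester. The step exploits the phloroglucinol pattern of ring A. O1 and C4a act as an O,C-dinucleophile, and C4a and C8 are equivalent by the mirror plane through O1, C8a and C6, so one regioisomer results. The peri pair C5–OMe/C4=O later allows selective demethylation.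

Key step: step 6

Remark: O1, C2–C8a and rings A, B, C refer to the flavanone half. Positions 3, 5, 7, 4' written with "kaempferol" refer to the flavonol half. Astragalin is taken as a purchasable natural product.

Step 1
Reactants: 1 astragalin (kaempferol 3-O-β-D-glucopyranoside)
Product: 2 7,4'-di-O-benzylkaempferol 3-O-β-D-glucopyranoside
Conditions: BnBr (2.3 equiv), K2CO3 (2.5 equiv), DMF, rt to 40 °C
Reagents that add atoms: benzyl bromide, BrCc1ccccc1
Why: Williamson ether synthesis in which K2CO3 ionises only the acidic 7-OH and 4'-OH, since the 5-OH is tied up in a hydrogen bond to C4=O, the sugar hydroxyls are far less acidic and the glucosyl residue blocks O3.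

Step 2
Reactants: 2 7,4'-di-O-benzylkaempferol 3-O-β-D-glucopyranoside
Product: 3 7,4'-di-O-benzylkaempferol (7-benzyloxy-2-(4-benzyloxyphenyl)-3,5-dihydroxychromen-4-one)
Conditions: 2 M HCl, EtOH/H2O, reflux
Reagents that add atoms: none
Why: Acid-catalysed glycoside (acetal) hydrolysis through the glucosyl oxocarbenium ion frees the enolic 3-OH, while aryl benzyl ethers are stable to dilute hot mineral acid.

Step 3
Reactants: 3 7,4'-di-O-benzylkaempferol; 4 4-fluorobenzaldehyde
Product: 5 4-(7,4'-di-O-benzylkaempferol-3-yloxy)benzaldehyde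
Conditions: Cs2CO3 (1.1 equiv), 4 (2 equiv), DMF, 90 °C, argon
Reagents that add atoms: none
Why: Nucleophilic aromatic substitution (addition–elimination through a Meisenheimer adduct stabilised by the para formyl group), in which one equivalent of base ionises the more acidic enolic 3-OH and not the chelated 5-OH, and exclusion of air protects the flavonolate from oxygenation.

Step 4
Reactants: 5 4-(7,4'-di-O-benzylkaempferol-3-yloxy)benzaldehyde; 6 tert-butyl diazoacetate
Product: 7 tert-butyl 3-[4-(7,4'-di-O-benzylkaempferol-3-yloxy)phenyl]-3-oxopropanoate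
Conditions: NbCl5 (5 mol%), CH2Cl2, rt
Reagents that add atoms: none
Why: Roskamp homologation, in which the diazo carbon adds to the Lewis-acid-bound aldehyde and a 1,2-hydride shift with loss of N2 gives the β-keto ester without touching the chromone or the benzyl ethers.

Step 5
Reactants: 7 tert-butyl 3-[4-(7,4'-di-O-benzylkaempferol-3-yloxy)phenyl]-3-oxopropanoate
Product: 8 tert-butyl (3R)-3-hydroxy-3-[4-(7,4'-di-O-benzylkaempferol-3-yloxy)phenyl]propanoate
Conditions: RuCl[(R,R)-TsDPEN](p-cymene) (1 mol%), HCO2H/Et3N 5:2, CH2Cl2, 30 °C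
Reagents that add atoms: none
Why: Noyori–Ikariya asymmetric transfer hydrogenation, in which hydride and proton pass from the Ru–H/N–H pair to the aryl ketone in an outer-sphere six-membered transition state whose CH/π contact between p-cymene and the aryl ring selects the face, so that the (R,R)-ligand should set the new carbinol center as R, while the vinylogous-ester carbonyl of the chromone is inert.

Step 6
Reactants: 8 tert-butyl (3R)-3-hydroxy-3-[4-(7,4'-di-O-benzylkaempferol-3-yloxy)phenyl]propanoate; 9 3,5-dimethoxyphenol
Product: 13 (2S)-2-[4-(7,4'-di-O-benzylkaempferol-3-yloxy)phenyl]-5,7-dimethoxychroman-4-one, via aryl ether tert-butyl ester 10 (not isolated), via aryloxy acid 11 (not isolated), via mixed trifluoroacetic anhydride 12 (not isolated)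
Conditions: 9 (1.5 equiv), PPh3, DIAD, CH2Cl2, 0 °C to rt; then same flask, TFA, (CF3CO)2O, 0 °C to rt; aq. NaHCO3
Reagents that add atoms: none
Why: PPh3/DIAD turn the (R)-carbinol of 8 into an alkoxyphosphonium ion that the phenol oxygen of 9 displaces in an SN2 sense (Mitsunobu aryl ether synthesis), which forms O1–C2 with inversion and so fixes (2S) from the stereocenter made in step 5. TFA then removes the tert-butyl group from 10, TFAA converts acid 11 into the mixed anhydride 12, and the ring A carbon ortho to O1 attacks the activated acyl carbon (intramolecular Friedel–Crafts acylation of a 3-aryloxypropanoic acid, the classical chroman-4-one closure), which forms C4–C4a. Ring C closes in a 6-exo-trig mode at the anhydride carbonyl, and no bond to C2 is touched in this second stage. Regioselectivity is secured by symmetry, since the two carbons ortho to O1 in the 3,5-dimethoxyphenyl ether are equivalent and each is ortho or para to three oxygen donors, while the para carbon cannot reach the tethered acyl group. Chemoselectivity in the first stage rests on the free, acidic OH of 9 as against the chelated 5-OH of the chromone, and forming the ether before the ketone avoids both C-alkylation of ring A at the benzylic carbon and the easy β-elimination of a β-activated ketone. Configurational integrity in acid relies on the β-acyl group and on the electron-poor chromon-3-yl oxygen, which both disfavour ionisation of the C2–O1 bond, and on starting the acid stage at 0 °C.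

Step 7
Reactants: 13 (2S)-2-[4-(7,4'-di-O-benzylkaempferol-3-yloxy)phenyl]-5,7-dimethoxychroman-4-one
Product: 14 CNP0173006.1, (2S)-5-hydroxy-7-methoxy-2-[4-(kaempferol-3-yloxy)phenyl]chroman-4-one
Conditions: BCl3 (10 equiv), pentamethylbenzene (6 equiv), CH2Cl2, −78 °C to 0 °C; MeOH, then aq. NaHCO3
Reagents that add atoms: none
Why: Lewis-acid ether cleavage in which BCl3 with pentamethylbenzene as a non-basic benzyl cation trap removes both aryl benzyl ethers in the cold, and on warming the boron chelate between C4=O and the peri C5–OMe delivers chloride to that methyl group only, whereas the unchelated C7–OMe and the diaryl ether (two sp2 C–O bonds) are inert and no bond to C2 is broken.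

Compound list
1 | astragalin (kaempferol 3-O-β-D-glucopyranoside) | OC[C@H]1O[C@@H](Oc2c(-c3ccc(O)cc3)oc3cc(O)cc(O)c3c2=O)[C@H](O)[C@@H](O)[C@@H]1O | starting material
2 | 7,4'-di-O-benzylkaempferol 3-O-β-D-glucopyranoside | OC[C@H]1O[C@@H](Oc2c(-c3ccc(OCc4ccccc4)cc3)oc3cc(OCc4ccccc4)cc(O)c3c2=O)[C@H](O)[C@@H](O)[C@@H]1O | intermediate
3 | 7,4'-di-O-benzylkaempferol | Oc1c(-c2ccc(OCc3ccccc3)cc2)oc2cc(OCc3ccccc3)cc(O)c2c1=O | intermediate
4 | 4-fluorobenzaldehyde | O=Cc1ccc(F)cc1 | starting material
5 | 4-(7,4'-di-O-benzylkaempferol-3-yloxy)benzaldehyde | O=Cc1ccc(Oc2c(-c3ccc(OCc4ccccc4)cc3)oc3cc(OCc4ccccc4)cc(O)c3c2=O)cc1 | intermediate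
6 | tert-butyl diazoacetate | CC(C)(C)OC(=O)C=[N+]=[N-] | starting material
7 | tert-butyl 3-[4-(7,4'-di-O-benzylkaempferol-3-yloxy)phenyl]-3-oxopropanoate | CC(C)(C)OC(=O)CC(=O)c1ccc(Oc2c(-c3ccc(OCc4ccccc4)cc3)oc3cc(OCc4ccccc4)cc(O)c3c2=O)cc1 | intermediate
8 | tert-butyl (3R)-3-hydroxy-3-[4-(7,4'-di-O-benzylkaempferol-3-yloxy)phenyl]propanoate | CC(C)(C)OC(=O)C[C@@H](O)c1ccc(Oc2c(-c3ccc(OCc4ccccc4)cc3)oc3cc(OCc4ccccc4)cc(O)c3c2=O)cc1 | intermediate
9 | 3,5-dimethoxyphenol | COc1cc(O)cc(OC)c1 | starting material
10 | tert-butyl (3S)-3-(3,5-dimethoxyphenoxy)-3-[4-(7,4'-di-O-benzylkaempferol-3-yloxy)phenyl]propanoate | CC(C)(C)OC(=O)C[C@H](Oc1cc(OC)cc(OC)c1)c1ccc(Oc2c(-c3ccc(OCc4ccccc4)cc3)oc3cc(OCc4ccccc4)cc(O)c3c2=O)cc1 | intermediate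
11 | (3S)-3-(3,5-dimethoxyphenoxy)-3-[4-(7,4'-di-O-benzylkaempferol-3-yloxy)phenyl]propanoic acid | OC(=O)C[C@H](Oc1cc(OC)cc(OC)c1)c1ccc(Oc2c(-c3ccc(OCc4ccccc4)cc3)oc3cc(OCc4ccccc4)cc(O)c3c2=O)cc1 | intermediate
12 | mixed anhydride of acid 11 and trifluoroacetic acid | O=C(OC(=O)C(F)(F)F)C[C@H](Oc1cc(OC)cc(OC)c1)c1ccc(Oc2c(-c3ccc(OCc4ccccc4)cc3)oc3cc(OCc4ccccc4)cc(O)c3c2=O)cc1 | intermediate
13 | (2S)-2-[4-(7,4'-di-O-benzylkaempferol-3-yloxy)phenyl]-5,7-dimethoxychroman-4-one | COc1cc(OC)c2c(c1)O[C@H](c1ccc(Oc3c(-c4ccc(OCc5ccccc5)cc4)oc4cc(OCc5ccccc5)cc(O)c4c3=O)cc1)CC2=O | intermediate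
14 | CNP0173006.1, (2S)-5-hydroxy-7-methoxy-2-[4-(kaempferol-3-yloxy)phenyl]chroman-4-one | COc1cc(O)c2c(c1)O[C@H](c1ccc(Oc3c(-c4ccc(O)cc4)oc4cc(O)cc(O)c4c3=O)cc1)CC2=O | target

Total step count: 7. Longest linear sequence: 7 steps (1 to 14).

Steps most likely to fail

**Step 6.**
- What may go wrong: β-elimination of the alkoxyphosphonium ion to the cinnamate, and partial ionisation at the benzylic carbon during the displacement or in the acid stage (loss of configuration, O-to-C benzyl migration). Transient tert-butylation of ring A is a further risk.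
- Not a concern: loss of a benzyl group in the acid stage would be harmless, because these groups are no longer needed after the ether is formed.

**Step 3.**
- What may go wrong: sluggish substitution by the delocalised, weakly nucleophilic flavonolate, thermal or oxidative breakdown of that anion on long heating, and competing arylation at O5.
- Fallback, from 3 back to 5: the uncatalysed addition–elimination is replaced by an Ullmann-type copper-catalysed C–O coupling. The partner is 4-iodobenzaldehyde (CuI 10 mol%, picolinic acid 20 mol%, K3PO4, DMSO, 80 °C, argon). The aryl–oxygen bond then forms at the metal, and electronic activation of the arene is not required.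
- This fallback makes no new compound (F0).

**Step 7.**
- What may go wrong: Lewis-acid-induced opening of ring C at C2–O1 with erosion of configuration, and incomplete discrimination between the two methyl ethers.
- Fallback, from 13 back to 14: the two kinds of C–O bond are cleaved by unrelated mechanisms, so that no boron halide meets the flavanone.
- MgI2·OEt2 (toluene/Et2O, 60 °C) cleaves only the chelated C5–OMe, by iodide attack on the methyl group inside a magnesium chelate. This gives (2S)-2-[4-(7,4'-di-O-benzylkaempferol-3-yloxy)phenyl]-5-hydroxy-7-methoxychroman-4-one F1.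
- Neutral hydrogenolysis (H2, Pd/C, EtOAc/THF, rt) then removes both benzyl groups to give 14.

Further compounds
F0 | step 3 | none | none
F1 | step 7 | (2S)-2-[4-(7,4'-di-O-benzylkaempferol-3-yloxy)phenyl]-5-hydroxy-7-methoxychroman-4-one | COc1cc(O)c2c(c1)O[C@H](c1ccc(Oc3c(-c4ccc(OCc5ccccc5)cc4)oc4cc(OCc5ccccc5)cc(O)c4c3=O)cc1)CC2=O
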